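The earlier runs and the new flask are calculated on assumed constants.

Set the J charge of this flask by one ratio, which Thursday's run gives without a clock.

| flask | E | J | D | remark | time |
|---|---|---|---|---|---|
| Thursday's | 0.13 M | 0.36 M | 0.020 M | run made earlier |  |
| east | 0.20 M | 1.40 M | 0.0200 M |  | 8.0 h |
| south | 0.20 M | 0.360 M | 0.0200 M |  | 8.0 h |
| north-west | 0.20 M | 0.720 M | 0.0200 M |  | 8.0 h |

Thursday's run (percent of the E charged)

| time / h | E / % | X / % |
|---|---|---|
| 0.167 | 94.6 | 3.1 |
| 0.417 | 89.8 | 6.2 |
| 0.833 | 80.3 | 12.6 |
| 1.33 | 70.2 | 19.2 |
| 1.50 | 68.9 | 20.3 |
| 2.00 | 58.5 | 27.3 |
| 3.00 | 47.8 | 35.0 |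

(scatter of a reading: 1 percentage point)

- the numbers in the tables scatter with a standard deviation of 1 percentage point
- what has gone from E into another species counts as reacted, even if it can come back

1. part of the E that has reacted at the end, east
2. part of the E that has reacted at the end, south
3. part of the E that has reacted at the end, north-west
4. what raising the concentration of J from its lowest to its highest value here does to the part of the E that has reacted (changes below 5 percentage points count as none) (it rises / it falls / no change)

E reacts with J to X, but in Thursday's run E and X do not add up: at 3.00 h E has lost 52.2% of its charge and X holds 35.0%, so the rest has gone into an unseen side channel. Dividing the rate into X by the rate into that channel removes time. A single J level has been run, so the path to X is assumed first order in J, and the loss of E first order in E along both channels. Dividing by the J charge then gives the capture ratio, a selectivity factor per unit of J, read here from the readings at 3.00 h: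

capture ratio = (X formed) / (E gone to the side) / (J charge) = 5.65 L mol⁻¹

share of reacted E found as X = ratio × J / (one + ratio × J)

At the J of south the share is 67.0%. E in Thursday's run falls at 0.246 h⁻¹, and that share of it, 0.165 h⁻¹, is the path to X. Two versions of south can be solved in the head, both with J held at its charge:

side channel at full pace throughout: reacted = 86.0%

side channel shut: reacted = 73.3%

The running side channel lifts south above the second version. But X takes J as it forms, about 0.0983 M of the 0.360 M if one J goes per X, and that pulls both versions down. In the readings the side take grows 2.42-fold from 0.833 h to 3.00 h, and X 2.78-fold. This reckoning takes the lift and the pull as roughly offsetting and stays with the second version: 73.3% for south, 92.9% for north-west and 99.4% for east, so reacted E rises with J.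

The forecast gives 99%, 80% and 95% for east, south and north-west and, for raising J, it rises, in its words “Reacted E therefore rises with J”, with south 6.7 percentage points above this reckoning.

The flask gives 99.1%, 72.8% and 91.4% for east, south and north-west: it rises, by 26 points.

    E + J → Z + X (k = 0.530 L mol⁻¹ h⁻¹)
    E ⇌ G (K = 0.650, k = 0.0400 h⁻¹)
    J + Z ⇌ L, settled at all times (K = 430 L mol⁻¹)
    E + D → Q (k = 3.10 L mol⁻¹ h⁻¹)

In south at 8.00 h, J has lost 0.205 M while X stands at 0.103 M, so the J lost is twice the X formed, and the other part stands as L, 0.102 M. For north-west the capture ratio, with J held at its charge, gives X a share of 80.3%, and at 8.00 h the flask holds as X 83.1% of the E reacted. With J lowered to 0.18 M in the same flask, the ratio on the same terms gives 50.4%, and at 8.00 h that neighbour holds as X 54.3% of the E reacted.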